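**Assumption:** the target has no stereocentre and no stereogenic double bond, so the "single enantiomer" is the one achiral structure drawn; alkene geometries are given only for acyclic intermediates and are lost on ring formation.

## Retrosynthetic overview

1. The phenols are unmasked last (tri-O-methyl ether, BBr3), so the aryl iodide is carried from the first step and no late iodination among three phenols is needed.
2. Oxazinone (enol lactone) ring ⇐ N-phenacyl pyrrole-2-carboxylic acid (cyclodehydration) ⇐ NH-pyrrole ester + 2-bromo-4'-methoxyacetophenone (N-alkylation).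
3. Pyrrole ring ⇐ 2,3-diaryl-3-chloropropeniminium salt + glycine methyl ester (N to the CH carbon, ester-bearing carbon to the C–Cl carbon); this fixes the 3-anisyl / 4-iodoanisyl pattern.
4. Iminium salt ⇐ enaminone ⇐ mono-iodinated desoxyanisoin ⇐ desoxyanisoin (ring-selective iodination of the benzyl-side anisole).
5. Ring order: pyrrole first, oxazinone second.

## Route

**Step 1**
Reactants: 1 desoxyanisoin [1,2-bis(4-methoxyphenyl)ethan-1-one]; 2 N-iodosuccinimide
Product: 3 2-(3-iodo-4-methoxyphenyl)-1-(4-methoxyphenyl)ethan-1-one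
Conditions: NIS (1.05 equiv), TFA (0.3 equiv), MeCN, rt, dark
Reagents that add atoms: N-iodosuccinimide, O=C1CCC(=O)N1I
Why: Electrophilic aromatic iodination goes to the benzyl-side anisole ring ortho to OMe (para blocked), because the other anisole ring is deactivated by its para acyl group and the first iodine slows a second; no stereocentre is formed.

**Step 2**
Reactants: 3 2-(3-iodo-4-methoxyphenyl)-1-(4-methoxyphenyl)ethan-1-one; 4 N,N-dimethylformamide dimethyl acetal
Product: 5 (E)-3-(dimethylamino)-2-(3-iodo-4-methoxyphenyl)-1-(4-methoxyphenyl)prop-2-en-1-one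
Conditions: DMF-DMA (3 equiv), DMF, 110 °C
Reagents that add atoms: N,N-dimethylformamide dimethyl acetal, COC(OC)N(C)C
Why: Enaminone formation by condensation of the doubly activated CH2 (between aryl and aroyl) with the amide acetal, driven by loss of methanol; the alkene geometry has no consequence later.

**Step 3**
Reactants: 5 (E)-3-(dimethylamino)-2-(3-iodo-4-methoxyphenyl)-1-(4-methoxyphenyl)prop-2-en-1-one; 6 phosphoryl chloride; 7 glycine methyl ester hydrochloride
Product: 9 methyl 4-(3-iodo-4-methoxyphenyl)-3-(4-methoxyphenyl)-1H-pyrrole-2-carboxylate, via chloropropeniminium dichlorophosphate 8 (not isolated)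
Conditions: POCl3 (1.1 equiv), CH2Cl2, rt to 40 °C; evaporate; then 7, NaH (4 equiv), DMF, rt to 90 °C
Reagents that add atoms: glycine methyl ester hydrochloride, COC(=O)CN.Cl (N, C2 and the ester of 9); phosphoryl chloride, O=P(Cl)(Cl)Cl (its chlorine stands in 8 only and is lost again before 9)
Why: Vilsmeier-type O-activation and chloride addition–elimination give the β-chloro vinylogous iminium salt; the glycine nitrogen then exchanges at the iminium CH and the ester-stabilised α-carbanion closes by addition–elimination at the C–Cl carbon with aromatisation (Gupton-type pyrrole annulation), placing the ester next to the 4-methoxyphenyl group and leaving C5 unsubstituted.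

**Step 4**
Reactants: 9 methyl 4-(3-iodo-4-methoxyphenyl)-3-(4-methoxyphenyl)-1H-pyrrole-2-carboxylate; 10 2-bromo-1-(4-methoxyphenyl)ethan-1-one
Product: 11 methyl 4-(3-iodo-4-methoxyphenyl)-3-(4-methoxyphenyl)-1-[2-(4-methoxyphenyl)-2-oxoethyl]-1H-pyrrole-2-carboxylate
Conditions: K2CO3, DMF, 50 °C
Reagents that add atoms: 2-bromo-1-(4-methoxyphenyl)ethan-1-one, COc1ccc(cc1)C(=O)CBr
Why: SN2 N-alkylation of the acidic 2-acylpyrrole N–H by the reactive α-bromoketone; ester, aryl iodide and methyl ethers are inert to carbonate.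

**Step 5**
Reactants: 11 methyl 4-(3-iodo-4-methoxyphenyl)-3-(4-methoxyphenyl)-1-[2-(4-methoxyphenyl)-2-oxoethyl]-1H-pyrrole-2-carboxylate; 12 lithium hydroxide
Product: 13 4-(3-iodo-4-methoxyphenyl)-3-(4-methoxyphenyl)-1-[2-(4-methoxyphenyl)-2-oxoethyl]-1H-pyrrole-2-carboxylic acid
Conditions: LiOH, THF/MeOH/H2O, 60 °C; then 1 M HCl to pH 2
Reagents that add atoms: lithium hydroxide, [Li+].[OH-]
Why: Saponification (acyl-oxygen cleavage) of the only ester frees the acid needed for ring closure; the ketone, aryl iodide and ethers survive aqueous hydroxide.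

**Step 6**
Reactants: 13 4-(3-iodo-4-methoxyphenyl)-3-(4-methoxyphenyl)-1-[2-(4-methoxyphenyl)-2-oxoethyl]-1H-pyrrole-2-carboxylic acid
Product: 14 7-(3-iodo-4-methoxyphenyl)-3,8-bis(4-methoxyphenyl)-1H-pyrrolo[2,1-c][1,4]oxazin-1-one (lukianol B tri-O-methyl ether)
Conditions: Ac2O, NaOAc, 100 °C
Reagents that add atoms: none
Why: Cyclodehydration: mixed-anhydride activation of the acid and O-acylation of the ketone enol (enolised toward N–CH2) close the six-membered enol lactone, as in the non-iodinated lukianol A series; the new alkene is endocyclic.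

**Step 7**
Reactants: 14 7-(3-iodo-4-methoxyphenyl)-3,8-bis(4-methoxyphenyl)-1H-pyrrolo[2,1-c][1,4]oxazin-1-one
Product: 15 lukianol B [7-(4-hydroxy-3-iodophenyl)-3,8-bis(4-hydroxyphenyl)-1H-pyrrolo[2,1-c][1,4]oxazin-1-one]
Conditions: BBr3 (6 equiv), CH2Cl2, −78 °C to rt; then H2O
Reagents that add atoms: none
Why: BBr3 ether cleavage removes all three aryl methyl groups as MeBr while the aryl iodide and the conjugated enol lactone are left intact, giving the achiral target.

## Compound list

1 | desoxyanisoin, 1,2-bis(4-methoxyphenyl)ethan-1-one | COc1ccc(CC(=O)c2ccc(OC)cc2)cc1 | starting material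
2 | N-iodosuccinimide | O=C1CCC(=O)N1I | starting material
3 | 2-(3-iodo-4-methoxyphenyl)-1-(4-methoxyphenyl)ethan-1-one | COc1ccc(cc1)C(=O)Cc1ccc(OC)c(I)c1 | intermediate
4 | N,N-dimethylformamide dimethyl acetal | COC(OC)N(C)C | starting material
5 | (E)-3-(dimethylamino)-2-(3-iodo-4-methoxyphenyl)-1-(4-methoxyphenyl)prop-2-en-1-one | CN(C)/C=C(\c1ccc(OC)c(I)c1)C(=O)c1ccc(OC)cc1 | intermediate
6 | phosphoryl chloride (POCl3) | O=P(Cl)(Cl)Cl | starting material
7 | glycine methyl ester hydrochloride | COC(=O)CN.Cl | starting material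
8 | N-[(2Z)-3-chloro-2-(3-iodo-4-methoxyphenyl)-3-(4-methoxyphenyl)prop-2-en-1-ylidene]-N-methylmethanaminium dichlorophosphate | C[N+](C)=C/C(c1ccc(OC)c(I)c1)=C(\Cl)c1ccc(OC)cc1.[O-]P(=O)(Cl)Cl | intermediate (not isolated)
9 | methyl 4-(3-iodo-4-methoxyphenyl)-3-(4-methoxyphenyl)-1H-pyrrole-2-carboxylate | COC(=O)c1[nH]cc(-c2ccc(OC)c(I)c2)c1-c1ccc(OC)cc1 | intermediate
10 | 2-bromo-1-(4-methoxyphenyl)ethan-1-one | COc1ccc(cc1)C(=O)CBr | starting material
11 | methyl 4-(3-iodo-4-methoxyphenyl)-3-(4-methoxyphenyl)-1-[2-(4-methoxyphenyl)-2-oxoethyl]-1H-pyrrole-2-carboxylate | COC(=O)c1n(CC(=O)c2ccc(OC)cc2)cc(-c2ccc(OC)c(I)c2)c1-c1ccc(OC)cc1 | intermediate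
12 | lithium hydroxide (LiOH) | [Li+].[OH-] | starting material
13 | 4-(3-iodo-4-methoxyphenyl)-3-(4-methoxyphenyl)-1-[2-(4-methoxyphenyl)-2-oxoethyl]-1H-pyrrole-2-carboxylic acid | OC(=O)c1n(CC(=O)c2ccc(OC)cc2)cc(-c2ccc(OC)c(I)c2)c1-c1ccc(OC)cc1 | intermediate
14 | 7-(3-iodo-4-methoxyphenyl)-3,8-bis(4-methoxyphenyl)-1H-pyrrolo[2,1-c][1,4]oxazin-1-one | O=c1oc(-c2ccc(OC)cc2)cn2cc(-c3ccc(OC)c(I)c3)c(-c3ccc(OC)cc3)c12 | intermediate
15 | lukianol B, 7-(4-hydroxy-3-iodophenyl)-3,8-bis(4-hydroxyphenyl)-1H-pyrrolo[2,1-c][1,4]oxazin-1-one | O=c1oc(-c2ccc(O)cc2)cn2cc(-c3ccc(O)c(I)c3)c(-c3ccc(O)cc3)c12 | target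

## Step count and risks

Total step count: 7. Longest linear sequence: 7 steps (1 → 15); the route is fully linear.

Steps most likely to fail:

**Step 1 (ring-selective mono-iodination).** Iodination at the ketone α-CH2, on the acyl-side ring, or twice on the benzyl-side ring could erode the yield. The fallback builds the iodinated ketone from two pieces instead of iodinating the finished ketone. It sets out from N-iodosuccinimide 2, which is spent on commercial 4-methoxyphenylacetic acid (NIS, cat. TFA, MeCN, rt) rather than on 1; there is only one arene and no ketone to compete, and the product is (3-iodo-4-methoxyphenyl)acetic acid F1. Friedel–Crafts acylation of anisole with F1 through its mixed trifluoroacetic anhydride (TFAA, cat. H3PO4, rt), para to the methoxy group, comes back to the route at 3.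

**Step 3 (one-pot chloroiminium formation and pyrrole annulation).** The moisture-sensitive salt 8, hot NaH/DMF in the presence of an aryl iodide, and a competing N-attack at the C–Cl carbon are the weak points. The fallback avoids POCl3 activation and NaH and reverses the polarity of ring closure: the carbanion attacks a ketone rather than displacing chloride. It sets out from enaminone 5: amine exchange with glycine methyl ester hydrochloride 7 (MeOH, 60 °C) gives the hydrogen-bonded secondary enaminone methyl N-[(Z)-2-(3-iodo-4-methoxyphenyl)-3-(4-methoxyphenyl)-3-oxoprop-1-en-1-yl]glycinate F2. NaOMe in MeOH at reflux then effects intramolecular Knoevenagel-type condensation of the glycinate CH2 onto the aryl ketone and dehydration, with the same regiochemistry, and comes back to the route at 9.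

**Step 7 (global demethylation on the enol lactone).** Lactone opening, incomplete cleavage of the hindered ortho-iodo anisole, or proto-deiodination by HBr could occur. The fallback moves the demethylation ahead of lactone formation, so the last step is a mild deacylation. It sets out from acid 13: BBr3 (CH2Cl2, −78 °C to rt) gives 3-(4-hydroxyphenyl)-4-(4-hydroxy-3-iodophenyl)-1-[2-(4-hydroxyphenyl)-2-oxoethyl]-1H-pyrrole-2-carboxylic acid F3. Ac2O/NaOAc (100 °C) closes the enol lactone and acetylates the three phenols to lukianol B triacetate F4. Mild methanolysis of the aryl acetates (NH4OAc, aqueous MeOH, rt) comes back to the route at 15.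

## Further compounds

F1 | step 1 | (3-iodo-4-methoxyphenyl)acetic acid | COc1ccc(CC(=O)O)cc1I
F2 | step 3 | methyl N-[(Z)-2-(3-iodo-4-methoxyphenyl)-3-(4-methoxyphenyl)-3-oxoprop-1-en-1-yl]glycinate | COC(=O)CN/C=C(/c1ccc(OC)c(I)c1)C(=O)c1ccc(OC)cc1
F3 | step 7 | 3-(4-hydroxyphenyl)-4-(4-hydroxy-3-iodophenyl)-1-[2-(4-hydroxyphenyl)-2-oxoethyl]-1H-pyrrole-2-carboxylic acid | OC(=O)c1n(CC(=O)c2ccc(O)cc2)cc(-c2ccc(O)c(I)c2)c1-c1ccc(O)cc1
F4 | step 7 | lukianol B triacetate, 4-[7-(4-acetoxy-3-iodophenyl)-8-(4-acetoxyphenyl)-1-oxo-1H-pyrrolo[2,1-c][1,4]oxazin-3-yl]phenyl acetate | CC(=O)Oc1ccc(cc1)-c1cn2cc(-c3ccc(OC(C)=O)c(I)c3)c(-c3ccc(OC(C)=O)cc3)c2c(=O)o1
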